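(The earlier runs and the new flask were computed on assumed constants, and the scatter is random.)

Read each flask as the fraction of its substrate charge still left, and take the natural logarithm of one over that fraction.

| setting | east | north-east | west | north |
|---|---|---|---|---|
| substrate | 0.120 M | 0.0480 M | 0.120 M | 0.120 M |
| partner | 0.144 M | 0.0720 M | 0.430 M | 0.144 M |
| free catalyst | 0.00600 M | 0.00600 M | 0.00600 M | 0.00600 M |
| time |  |  |  | 23 min |

| run | time / min | [substrate] / M |
|---|---|---|
| east run | 0.36 | 0.1116 |
| east run | 0.58 | 0.1100 |
| east run | 0.91 | 0.1064 |
| east run | 1.4 | 0.1044 |
| east run | 2.3 | 0.1010 |
| east run | 3.6 | 0.0994 |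
| east run | 5.7 | 0.0976 |
| east run | 9.1 | 0.0972 |
| north-east run | 0.36 | 0.0471 |
| north-east run | 0.58 | 0.0462 |
| north-east run | 0.91 | 0.0448 |
| north-east run | 1.4 | 0.0452 |
| north-east run | 2.3 | 0.0445 |
| north-east run | 3.6 | 0.0430 |
| north-east run | 5.7 | 0.0434 |
| north-east run | 9.1 | 0.0430 |
| west run | 0.36 | 0.0981 |
| west run | 0.58 | 0.0913 |
| west run | 0.91 | 0.0845 |
| west run | 1.4 | 0.0783 |
| west run | 2.3 | 0.0726 |
| west run | 3.6 | 0.0679 |
| west run | 5.7 | 0.0643 |
| west run | 9.1 | 0.0625 |

(each reading ± 4 × 10⁻⁴ M)

* how the opening rate goes with [partner] round the charge of the east run: the exponent of the rate at two percent of substrate gone to target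
* how the opening rate goes with [substrate] round the charge of the east run: the exponent of the rate at two percent of substrate gone to target (one fixed amount of target, the same in the runs compared)
* substrate in the north run at 23 min, as a share of the substrate charged

- Overall: substrate + partner -> target, with free catalyst as catalyst.
- Constant volume, constant temperature.
- An order is taken over about fifteen percent of the charge, up and down.

We call that logarithm at the last reading the reach of a flask, and read it as 0.211 in the east run and 0.652 in the west run. The share of its reach that a flask has used by a given time serves as its clock.

Follow the east run. In the first 0.36 min the fraction left falls to 93.0%, which uses 34.4% of the reach at a logarithmic pace of 0.202 /min. By 0.91 min, the middle of the run, 57.1% is used, and the west run, with its far larger reach, has used 53.8% at that time. Between 3.6 min and 9.1 min the east pace reads 0.00407 /min, slower than the opening pace by a factor of 49.6, yet the reaction has taken 15.8% of the partner charge. We read this as a catalyst losing its power on a clock of its own.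

Two things follow for us. The north run repeats the east charge, so we hold the reach as read and commit to 81.0% left at 23 min. And 2 percent of the east substrate turned is a logarithm of 0.0202, which costs the east run 9.57% of its reach but the west run 3.10%. The west run therefore reaches that fixed amount of target earlier on its clock than the east run, and we expect both exponents above 1.

The forecast gives 1 in partner, 1 in substrate and 80.5% left, on the grounds of “a catalyst that dies on its own clock”. Its exponents are lower than our expectation, and its fraction left lies a little under ours.

The simulation gives 1.2 in partner, 1.2 in substrate and 80.0% left.

    free catalyst + substrate + partner → target + free catalyst (343.8 /M²/min)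
    2 free catalyst → 2 spent catalyst (247.8 /M/min)
    partner → lost reagent (0.1668 /min)

The north run's 80.0% is a reach of 0.223, against the 0.211 read from the east run. With the passing of free catalyst into spent catalyst taken away, the same north run keeps 40.7%, the partner exponent drops to 1.0, and the substrate exponent drops to 1.0. In the west run a quarter of the charge is target at 0.621 min, which is 44.1% of its reach, and the east run has used 41.3% of its own at 0.58 min.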